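**Retrosynthetic overview**
- The strategy rests on the O1–C2–C3 corner of the tetrahydrofuran ring: C2 carries an aryl group and the ring oxygen O1, and C3 carries a one-carbon arm. This is the pattern left when an oxygen and CO are added across an aryl alkyne.
- Target ⇐ desilylation, ester reduction, C3 epimerisation and face-selective hydrogenation of C2=C3 in a methyl 2,5-diaryl-4-(silyloxymethyl)-4,5-dihydrofuran-3-carboxylate.
- Dihydrofuran ester ⇐ divalent-palladium 5-endo-dig oxypalladation–methoxycarbonylation of a (1R,2R)-1,4-diaryl-2-(silyloxymethyl)but-3-yn-1-ol. This is the only ring-forming step and makes O1–C2 and the C3–ester bond.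
- Alkynol ⇐ Sonogashira coupling of a terminal alkyne with silylated 4-bromo-2-methoxyphenol; terminal alkyne ⇐ one-carbon homologation of an aldehyde.
- Aldehyde ⇐ Evans syn-aldol of silylated vanillin with the 3-silyloxypropanoyl imide of (R)-4-benzyl-oxazolidin-2-one, which sets C4 and C5 (both R, cis in the ring).

Key step: step 13

Remarks: TBS = tert-butyldimethylsilyl, TES = triethylsilyl. Assumption: the boron enolate of the 3-silyloxypropanoyl imide follows the same syn and facial sense as the parent propanoyl imide, so the (R)-benzyl auxiliary gives the (2R,3R) adduct.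

**Step 1**
Reactants: 1 vanillin; 2 tert-butyldimethylsilyl chloride
Product: 3 4-(TBS-oxy)-3-methoxybenzaldehyde
Conditions: TBSCl, imidazole, DMF, rt
Reagents that add atoms: tert-butyldimethylsilyl chloride (2), C[Si](C)(Cl)C(C)(C)C
Why: Imidazole-promoted silyl ether formation on the phenol is routine and leaves the aldehyde untouched.

**Step 2**
Reactants: 4 4-bromo-2-methoxyphenol; 2 tert-butyldimethylsilyl chloride
Product: 5 (4-bromo-2-methoxyphenoxy)(tert-butyl)dimethylsilane
Conditions: TBSCl, imidazole, DMF, rt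
Reagents that add atoms: tert-butyldimethylsilyl chloride (2), C[Si](C)(Cl)C(C)(C)C
Why: The same phenol silylation applies, and the aryl bromide is inert to it.

**Step 3**
Reactants: 6 methyl 3-hydroxypropanoate; 2 tert-butyldimethylsilyl chloride
Product: 7 methyl 3-(TBS-oxy)propanoate
Conditions: TBSCl, imidazole, CH2Cl2, 0 °C to rt
Reagents that add atoms: tert-butyldimethylsilyl chloride (2), C[Si](C)(Cl)C(C)(C)C
Why: Silylation of the primary alcohol under imidazole catalysis should proceed without touching the ester.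

**Step 4**
Reactants: 7 methyl 3-(TBS-oxy)propanoate
Product: 8 3-(TBS-oxy)propanoic acid
Conditions: LiOH·H2O, THF/H2O, 0 °C; then cold dilute HCl to pH 4
Reagents that add atoms: lithium hydroxide, [Li+].[OH-]
Why: Ester saponification at 0 °C should outrun β-elimination of the silyloxy group, and the primary TBS ether tolerates the brief mild acidification.

**Step 5**
Reactants: 8 3-(TBS-oxy)propanoic acid; 9 (R)-4-benzyl-oxazolidin-2-one
Product: 11 (R)-4-benzyl-3-[3-(TBS-oxy)propanoyl]oxazolidin-2-one, via mixed pivalic anhydride 10 (not isolated)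
Conditions: PivCl, Et3N, THF, −20 °C; then 9, LiCl, −20 °C to rt
Reagents that add atoms: none
Why: N-acylation of the oxazolidinone through the mixed pivalic anhydride with LiCl/Et3N activation is a standard auxiliary loading that avoids strong base and hence β-elimination of the silyloxy group.

**Step 6**
Reactants: 11 (R)-4-benzyl-3-[3-(TBS-oxy)propanoyl]oxazolidin-2-one; 3 4-(TBS-oxy)-3-methoxybenzaldehyde
Product: 14 (R)-4-benzyl-3-{(2R,3R)-3-hydroxy-3-[4-(TBS-oxy)-3-methoxyphenyl]-2-[(TBS-oxy)methyl]propanoyl}oxazolidin-2-one (syn aldol), via dibutylboron Z-enolate 12 (not isolated), via dibutylboron aldolate 13 (not isolated)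
Conditions: Bu2BOTf, i-Pr2NEt, CH2Cl2, 0 °C; then 3, −78 to 0 °C; pH 7 buffer, MeOH, H2O2, 0 °C
Reagents that add atoms: none
Why: In this Evans boron syn-aldol the Z-enolate reacts through a closed Zimmerman–Traxler chair on the enolate face remote from the benzyl group, which with the (R)-auxiliary should set both the silyloxymethyl-bearing carbon and the carbinol carbon as R, the later C4 and C5 with their cis relationship.

**Step 7**
Reactants: 14 syn aldol adduct
Product: 15 (R)-4-benzyl-3-{(2R,3R)-3-[4-(TBS-oxy)-3-methoxyphenyl]-2-[(TBS-oxy)methyl]-3-(TES-oxy)propanoyl}oxazolidin-2-one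
Conditions: TESOTf, 2,6-lutidine, CH2Cl2, −78 to 0 °C
Reagents that add atoms: triethylsilyl trifluoromethanesulfonate, CC[Si](CC)(CC)OS(=O)(=O)C(F)(F)F
Why: Silyl triflate silylation of the hindered benzylic alcohol blocks retro-aldol and installs a triethylsilyl ether that can later be removed in the presence of the TBS ethers.

**Step 8**
Reactants: 15 TES-protected aldol imide
Product: 16 (2R,3R)-3-[4-(TBS-oxy)-3-methoxyphenyl]-2-[(TBS-oxy)methyl]-3-(TES-oxy)propan-1-ol
Conditions: LiBH4, MeOH (1 equiv), THF, 0 °C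
Reagents that add atoms: none
Why: Reductive cleavage of the N-acyl oxazolidinone by LiBH4 at the exocyclic carbonyl should give the primary alcohol and release the auxiliary without affecting silyl ethers or stereocentres.

**Step 9**
Reactants: 16 primary alcohol
Product: 17 (2R,3R)-3-[4-(TBS-oxy)-3-methoxyphenyl]-2-[(TBS-oxy)methyl]-3-(TES-oxy)propanal
Conditions: Dess–Martin periodinane, NaHCO3, CH2Cl2, 0 °C to rt; used crude
Reagents that add atoms: none
Why: Dess–Martin oxidation under bicarbonate buffering is near-neutral, so the α-branched aldehyde flanked by two β-silyloxy groups should form without epimerisation or elimination.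

**Step 10**
Reactants: 17 aldehyde
Product: 18 (3R,4R)-4-[4-(TBS-oxy)-3-methoxyphenyl]-3-[(TBS-oxy)methyl]-4-(TES-oxy)but-1-yne
Conditions: TMSCHN2, n-BuLi, THF, −78 °C; then 17, −78 °C to rt
Reagents that add atoms: trimethylsilyldiazomethane, C[Si](C)(C)C=[N+]=[N-]
Why: In this Colvin rearrangement lithiated trimethylsilyldiazomethane adds to the aldehyde, Peterson-type loss of silanolate and then of nitrogen gives an alkylidene carbene whose 1,2-hydride shift furnishes the terminal alkyne, and the aprotic low-temperature medium spares the α-stereocentre and the aryl silyl ether that carbonate in methanol would cleave.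

**Step 11**
Reactants: 18 terminal alkyne; 5 (4-bromo-2-methoxyphenoxy)(tert-butyl)dimethylsilane
Product: 19 (3R,4R)-1,4-bis[4-(TBS-oxy)-3-methoxyphenyl]-3-[(TBS-oxy)methyl]-4-(TES-oxy)but-1-yne
Conditions: Pd(PhCN)2Cl2 (cat.), [(t-Bu)3PH]BF4 (cat.), CuI (cat.), i-Pr2NH, dioxane, rt
Reagents that add atoms: none
Why: Sonogashira coupling with the bulky electron-rich trialkylphosphine system engages electron-rich aryl bromides at room temperature, and the amine base does not disturb silyl ethers or the propargylic stereocentre.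

**Step 12**
Reactants: 19 TES-protected diaryl alkyne
Product: 20 (1R,2R)-1,4-bis[4-(TBS-oxy)-3-methoxyphenyl]-2-[(TBS-oxy)methyl]but-3-yn-1-ol
Conditions: HF·pyridine, pyridine, THF, 0 °C
Reagents that add atoms: none
Why: Selective silyl ether cleavage relies on the higher lability of the triethylsilyl ether towards buffered acidic fluoride compared with the primary alkyl and the aryl TBS ethers, and the non-solvolytic medium protects the electron-rich benzylic carbinol.

**Step 13**
Reactants: 20 (1R,2R)-1,4-diaryl-2-(silyloxymethyl)but-3-yn-1-ol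
Product: 21 methyl (4R,5R)-2,5-bis[4-(TBS-oxy)-3-methoxyphenyl]-4-[(TBS-oxy)methyl]-4,5-dihydrofuran-3-carboxylate (C4 and C5 substituents cis)
Conditions: Pd(OCOCF3)2 (cat.), p-benzoquinone, CO (1 atm), MeOH/CH2Cl2, 0 °C to rt
Reagents that add atoms: carbon monoxide, [C-]#[O+]; methanol, CO
Why: Divalent palladium coordinates the alkyne, the C5 hydroxyl attacks the aryl-bearing alkyne carbon anti to the metal to form O1–C2 and a vinylpalladium at C3, this inserts CO and methanol cleaves the acylpalladium to the methyl ester (the C3–ester carbon bond), and p-benzoquinone returns the released zerovalent palladium to the divalent state. The closest known reaction type is the divalent-palladium oxidative cyclisation–alkoxycarbonylation of 2-alkynylphenols and homopropargylic alcohols under CO with a quinone or CuCl2 reoxidant. The dihydrofuran ring is closed in the 5-endo-dig mode. No stereocentre is created, and C4 and C5 pass through unchanged because neither takes part in bond making. The step needs 5-endo regiochemistry and chemoselectivity for the tethered hydroxyl over methanol and for CO capture over protodepalladation. The electron-rich aryl group polarises the coordinated alkyne towards attack at C2, the 4-exo alternative would be a strained oxetane, the tether gives the intramolecular oxygen the advantage, and a CO atmosphere at low temperature favours insertion.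

**Step 14**
Reactants: 21 dihydrofuran ester
Product: 22 methyl (2S,3R,4R,5R)-2,5-bis[4-(TBS-oxy)-3-methoxyphenyl]-4-[(TBS-oxy)methyl]tetrahydrofuran-3-carboxylate (all-cis)
Conditions: H2 (5 bar), Rh/Al2O3 (5 wt% Rh), EtOAc, rt
Reagents that add atoms: none
Why: Heterogeneous syn-hydrogenation on rhodium, which has little tendency to hydrogenolyse benzylic C–O bonds, should deliver both hydrogens to the face opposite the C4 silyloxymethyl and C5 aryl groups, setting C2 with its aryl cis to the C5 aryl and leaving the C3 ester temporarily cis to its neighbours.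

**Step 15**
Reactants: 22 all-cis ester
Product: 23 methyl (2S,3S,4R,5R)-2,5-bis[4-(TBS-oxy)-3-methoxyphenyl]-4-[(TBS-oxy)methyl]tetrahydrofuran-3-carboxylate (ester trans to the C2 aryl and to the C4 arm)
Conditions: DBU, anhydrous toluene, 60 °C
Reagents that add atoms: none
Why: Base-mediated epimerisation through the C3 ester enolate is a thermodynamic equilibration that should move the ester out of the all-cis arrangement to the face trans to both neighbours, setting C3 while the non-acidic C2, C4 and C5 stay fixed.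

**Step 16**
Reactants: 23 trans ester
Product: 24 [(2S,3R,4R,5R)-2,5-bis[4-(TBS-oxy)-3-methoxyphenyl]-4-[(TBS-oxy)methyl]tetrahydrofuran-3-yl]methanol
Conditions: LiAlH4, THF, 0 °C
Reagents that add atoms: none
Why: Hydride reduction of the ester to the primary alcohol removes the epimerisable carbonyl and so locks C3, with no other group reducible under these conditions.

**Step 17**
Reactants: 24 tris-silyl ether
Product: 25 [(2S,3R,4R,5R)-2,5-bis(4-hydroxy-3-methoxyphenyl)tetrahydrofuran-3,4-diyl]dimethanol (target)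
Conditions: TBAF, AcOH, THF, 0 °C to rt
Reagents that add atoms: none
Why: Fluoride-mediated global desilylation, buffered with acetic acid to keep the liberated phenols protonated, should remove the two aryl and the one alkyl TBS ethers without touching the tetrahydrofuran stereocentres.

**Compound list**
1 | vanillin | COc1cc(C=O)ccc1O | starting material
2 | tert-butyldimethylsilyl chloride | C[Si](C)(Cl)C(C)(C)C | starting material
3 | 4-(TBS-oxy)-3-methoxybenzaldehyde | COc1cc(C=O)ccc1O[Si](C)(C)C(C)(C)C | intermediate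
4 | 4-bromo-2-methoxyphenol | COc1cc(Br)ccc1O | starting material
5 | (4-bromo-2-methoxyphenoxy)(tert-butyl)dimethylsilane | COc1cc(Br)ccc1O[Si](C)(C)C(C)(C)C | intermediate
6 | methyl 3-hydroxypropanoate | COC(=O)CCO | starting material
7 | methyl 3-(TBS-oxy)propanoate | COC(=O)CCO[Si](C)(C)C(C)(C)C | intermediate
8 | 3-(TBS-oxy)propanoic acid | OC(=O)CCO[Si](C)(C)C(C)(C)C | intermediate
9 | (R)-4-benzyl-oxazolidin-2-one | O=C1N[C@H](Cc2ccccc2)CO1 | starting material
10 | 3-(TBS-oxy)propanoic pivalic anhydride (not isolated) | CC(C)(C)C(=O)OC(=O)CCO[Si](C)(C)C(C)(C)C | intermediate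
11 | (R)-4-benzyl-3-[3-(TBS-oxy)propanoyl]oxazolidin-2-one | O=C(CCO[Si](C)(C)C(C)(C)C)N1[C@H](Cc2ccccc2)COC1=O | intermediate
12 | dibutylboron Z-enolate of 11 (not isolated) | CCCCB(CCCC)O/C(=C\CO[Si](C)(C)C(C)(C)C)N1[C@H](Cc2ccccc2)COC1=O | intermediate
13 | dibutylboron aldolate of 14 (not isolated) | CCCCB(CCCC)O[C@@H](c1ccc(O[Si](C)(C)C(C)(C)C)c(OC)c1)[C@@H](CO[Si](C)(C)C(C)(C)C)C(=O)N1[C@H](Cc2ccccc2)COC1=O | intermediate
14 | (R)-4-benzyl-3-{(2R,3R)-3-hydroxy-3-[4-(TBS-oxy)-3-methoxyphenyl]-2-[(TBS-oxy)methyl]propanoyl}oxazolidin-2-one | O[C@@H](c1ccc(O[Si](C)(C)C(C)(C)C)c(OC)c1)[C@@H](CO[Si](C)(C)C(C)(C)C)C(=O)N1[C@H](Cc2ccccc2)COC1=O | intermediate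
15 | TES ether of 14 | CC[Si](CC)(CC)O[C@@H](c1ccc(O[Si](C)(C)C(C)(C)C)c(OC)c1)[C@@H](CO[Si](C)(C)C(C)(C)C)C(=O)N1[C@H](Cc2ccccc2)COC1=O | intermediate
16 | (2R,3R)-3-[4-(TBS-oxy)-3-methoxyphenyl]-2-[(TBS-oxy)methyl]-3-(TES-oxy)propan-1-ol | CC[Si](CC)(CC)O[C@@H](c1ccc(O[Si](C)(C)C(C)(C)C)c(OC)c1)[C@@H](CO[Si](C)(C)C(C)(C)C)CO | intermediate
17 | (2R,3R)-3-[4-(TBS-oxy)-3-methoxyphenyl]-2-[(TBS-oxy)methyl]-3-(TES-oxy)propanal | CC[Si](CC)(CC)O[C@@H](c1ccc(O[Si](C)(C)C(C)(C)C)c(OC)c1)[C@@H](CO[Si](C)(C)C(C)(C)C)C=O | intermediate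
18 | (3R,4R)-4-[4-(TBS-oxy)-3-methoxyphenyl]-3-[(TBS-oxy)methyl]-4-(TES-oxy)but-1-yne | CC[Si](CC)(CC)O[C@@H](c1ccc(O[Si](C)(C)C(C)(C)C)c(OC)c1)[C@@H](CO[Si](C)(C)C(C)(C)C)C#C | intermediate
19 | (3R,4R)-1,4-bis[4-(TBS-oxy)-3-methoxyphenyl]-3-[(TBS-oxy)methyl]-4-(TES-oxy)but-1-yne | CC[Si](CC)(CC)O[C@@H](c1ccc(O[Si](C)(C)C(C)(C)C)c(OC)c1)[C@@H](CO[Si](C)(C)C(C)(C)C)C#Cc1ccc(O[Si](C)(C)C(C)(C)C)c(OC)c1 | intermediate
20 | (1R,2R)-1,4-bis[4-(TBS-oxy)-3-methoxyphenyl]-2-[(TBS-oxy)methyl]but-3-yn-1-ol | O[C@@H](c1ccc(O[Si](C)(C)C(C)(C)C)c(OC)c1)[C@@H](CO[Si](C)(C)C(C)(C)C)C#Cc1ccc(O[Si](C)(C)C(C)(C)C)c(OC)c1 | intermediate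
21 | methyl (4R,5R)-2,5-bis[4-(TBS-oxy)-3-methoxyphenyl]-4-[(TBS-oxy)methyl]-4,5-dihydrofuran-3-carboxylate | COc1cc(C2=C(C(=O)OC)[C@H](CO[Si](C)(C)C(C)(C)C)[C@H](c3ccc(O[Si](C)(C)C(C)(C)C)c(OC)c3)O2)ccc1O[Si](C)(C)C(C)(C)C | intermediate
22 | methyl (2S,3R,4R,5R)-2,5-bis[4-(TBS-oxy)-3-methoxyphenyl]-4-[(TBS-oxy)methyl]tetrahydrofuran-3-carboxylate (all-cis) | COc1cc([C@H]2O[C@@H](c3ccc(O[Si](C)(C)C(C)(C)C)c(OC)c3)[C@@H](CO[Si](C)(C)C(C)(C)C)[C@H]2C(=O)OC)ccc1O[Si](C)(C)C(C)(C)C | intermediate
23 | methyl (2S,3S,4R,5R)-2,5-bis[4-(TBS-oxy)-3-methoxyphenyl]-4-[(TBS-oxy)methyl]tetrahydrofuran-3-carboxylate | COc1cc([C@H]2O[C@@H](c3ccc(O[Si](C)(C)C(C)(C)C)c(OC)c3)[C@@H](CO[Si](C)(C)C(C)(C)C)[C@@H]2C(=O)OC)ccc1O[Si](C)(C)C(C)(C)C | intermediate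
24 | [(2S,3R,4R,5R)-2,5-bis[4-(TBS-oxy)-3-methoxyphenyl]-4-[(TBS-oxy)methyl]tetrahydrofuran-3-yl]methanol | COc1cc([C@H]2O[C@@H](c3ccc(O[Si](C)(C)C(C)(C)C)c(OC)c3)[C@@H](CO[Si](C)(C)C(C)(C)C)[C@@H]2CO)ccc1O[Si](C)(C)C(C)(C)C | intermediate
25 | [(2S,3R,4R,5R)-2,5-bis(4-hydroxy-3-methoxyphenyl)tetrahydrofuran-3,4-diyl]dimethanol | COc1cc([C@H]2O[C@@H](c3ccc(O)c(OC)c3)[C@@H](CO)[C@@H]2CO)ccc1O | target

**Step count and risks**
Total step count: 17. Longest linear sequence: 15 steps (steps 3 to 17, from methyl 3-hydroxypropanoate).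

Steps most likely to fail:

1. **Step 13 (cyclisation–carbonylation).** The vinylpalladium may be protonated before it captures CO, giving the ester-free dihydrofuran. Methanol may add to the alkyne in place of the tethered hydroxyl. The acylpalladium may be trapped by a second vinylpalladium to give a ketone. The trifluoroacetic acid released may ionise the electron-rich benzylic C5–O bond or loosen silyl ethers. Fallback, from 20: ring closure and carbonylation are separated. Treatment of 20 with iodine and NaHCO3 in MeCN at 0 °C is a 5-endo-dig iodocyclisation that should give the (4R,5R)-3-iodo-2,5-diaryl-4-(silyloxymethyl)-4,5-dihydrofuran F1. This vinyl iodide is then methoxycarbonylated with Pd(PPh3)4 (cat.), CO (1 atm), MeOH and Et3N in DMF at 50 °C. The same O1–C2 and C3–ester bonds are formed and the route is rejoined at 21.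

2. **Step 14 (hydrogenation).** The tetrasubstituted, donor–acceptor C2=C3 bond may resist hydrogen uptake. Forcing conditions may saturate the arenes or hydrogenolyse the benzylic C–O bonds, and facial selectivity may be incomplete. Fallback, from 21: conjugate reduction with ligated copper hydride (Cu(OAc)2·H2O, 1,2-bis(diphenylphosphino)benzene, polymethylhydrosiloxane, t-BuOH, toluene, rt). Hydride should add to C2 from the face opposite the C4 and C5 groups, and the copper enolate is protonated at C3 without control. The mixture of C3 epimers is not separated but taken through the DBU equilibration of step 15, so the route is rejoined at 23.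

3. **Step 10 (aldehyde to alkyne).** The basic diazomethane anion may deprotonate the α-carbon, so that the C4 stereocentre is epimerised or a β-silyloxy group is eliminated before addition to the carbonyl. Fallback, from 17: the aldehyde is converted under non-basic conditions (CBr4, PPh3, Et3N, CH2Cl2, 0 °C; Corey–Fuchs olefination) into the 1,1-dibromoalkene F2. F2 is treated with n-BuLi (2.2 equiv, THF, −78 °C), giving by bromine–lithium exchange and Fritsch–Buttenberg–Wiechell rearrangement the lithium acetylide F3. Aqueous quench protonates it and the route is rejoined at 18.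

**Further compounds**
F1 | step 13 | (4R,5R)-3-iodo-2,5-bis[4-(TBS-oxy)-3-methoxyphenyl]-4-[(TBS-oxy)methyl]-4,5-dihydrofuran | COc1cc(C2=C(I)[C@H](CO[Si](C)(C)C(C)(C)C)[C@H](c3ccc(O[Si](C)(C)C(C)(C)C)c(OC)c3)O2)ccc1O[Si](C)(C)C(C)(C)C
F0 | step 14 | none | none
F2 | step 10 | (3R,4R)-1,1-dibromo-4-[4-(TBS-oxy)-3-methoxyphenyl]-3-[(TBS-oxy)methyl]-4-(TES-oxy)but-1-ene | CC[Si](CC)(CC)O[C@@H](c1ccc(O[Si](C)(C)C(C)(C)C)c(OC)c1)[C@@H](CO[Si](C)(C)C(C)(C)C)C=C(Br)Br
F3 | step 10 | lithium acetylide of 18 | CC[Si](CC)(CC)O[C@@H](c1ccc(O[Si](C)(C)C(C)(C)C)c(OC)c1)[C@@H](CO[Si](C)(C)C(C)(C)C)C#C[Li]
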